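The data are calculated with constants of no real substance; noise was put on by code.

Time is the plainest thing in the red run: target climbs fast, then creeps, as a level bimolecular pair does.

the same everywhere: starting material 0.10 M
- red: coupling partner 1.2 equiv; second substrate 1 equiv; protic impurity 5 mM; temperature 65 °C; run made earlier
- amber: coupling partner 1.2 equiv; second substrate 0.67 equiv; protic impurity 5 mM; temperature 76 °C; run made earlier
- green: coupling partner 1.2 equiv; second substrate 1.5 equiv; protic impurity 5 mM; temperature 65 °C; run made earlier
- dawn: coupling partner 1.20 equiv; second substrate 1.00 equiv; protic impurity 5.00 mM; temperature 70 °C; everything together at the start; time 15 d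
- midnight: coupling partner 1.20 equiv (in portions, 5, over 12 d); second substrate 1.00 equiv; protic impurity 5.00 mM; temperature 70 °C; first portion at the start, last at 12 d; time 15 d
- summer: coupling partner 1.20 equiv (fed, over 12 d); second substrate 1.00 equiv; protic impurity 5.00 mM; the addition at 40 °C, then warmed to 70 °C; the feed brings no volume worth counting; time 15 d
- autumn: coupling partner 1.20 equiv; second substrate 1.00 equiv; protic impurity 5.00 mM; everything together at the start at 40 °C, warmed to 70 °C at 12 d; time 15 d
- winter: coupling partner 1.20 equiv (fed, over 12 d); second substrate 1.00 equiv; protic impurity 5.00 mM; temperature 70 °C; all else is in the flask from the start; the feed brings no volume worth counting; time 15 d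

| run | time / d | target / % |
|---|---|---|
| red | 1.25 | 24.9 |
| red | 2.08 | 28.7 |
| red | 3.00 | 31.6 |
| red | 5.00 | 34.9 |
| red | 10.0 | 39.8 |
| red | 15.0 | 42.0 |
| amber | 1.25 | 41.2 |
| amber | 2.08 | 46.3 |
| amber | 3.00 | 49.5 |
| amber | 5.00 | 53.7 |
| amber | 10.0 | 57.6 |
| amber | 15.0 | 59.8 |
| green | 1.25 | 20.3 |
| green | 2.08 | 22.9 |
| green | 3.00 | 24.2 |
| green | 5.00 | 26.0 |
| green | 10.0 | 28.3 |
| green | 15.0 | 29.1 |

(scatter of a reading: 0.3 percentage points)

- the analysis behind the earlier runs scatters by 0.3 percentage points, standard deviation
- what may be going on: second substrate + coupling partner -> second product; starting material + second substrate -> cross product; starting material + coupling partner -> target; starting material + protic impurity -> quenched substrate; 2 second substrate -> self-condensation product; target <-> isomer of the product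

- the flask that comes out highest in amount of target, in percent of the starting material charged, or "all alike" when all lie within 1.5 percentage points (dawn / midnight / summer / autumn / winter / all alike)
- target at the end, in percent of the starting material charged, dawn
- target at the end, in percent of the starting material charged, midnight
- target at the end, in percent of the starting material charged, summer
- target at the end, in percent of the starting material charged, autumn
- target at the end, in percent of the starting material charged, winter

**Pair life.** Integrating a second-order rate for a level pair gives target = Y·t/(t+τ), where Y is the limit and τ the pair life, the second-order half-life. The first and last red readings give τ = 0.999 d and Y = 44.8%. The same two amber readings give 0.642 d, though with less second substrate, so the geometric mean, 0.801 d, serves roughly for 70 °C.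

**Two extremes.** My assumption is that, protic impurity set aside, starting material and second substrate, charged level, consume each other at this same pace. Free starting material is then the inverse of one plus x, where x counts elapsed pair lives. In one pair life the feed brings coupling partner equal to N = 0.0801 of the starting material charged. Feed equals free starting material at x = 3.07, and there stands the crossing share, 0.246, the fraction of starting material still free when the fed coupling partner catches it. Large N sends this share towards the whole charge; dawn, with everything in at the start, is that end, and there I expect target near Y. Small N sends it towards nothing. Winter lies near that second end, because the pair life is shorter than the feed. In this reckoning coupling partner is the limiting reagent in winter until the crossing, and I put winter's target near the crossing share.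

**The forecast.** It holds that “Feeding leaves the competition unchanged”. It names winter highest, with dawn 43.8%, midnight 44.2%, summer 40.5%, autumn 40.5% and winter 44.4%. My reckoning differs on winter, with 0.246 of the charge against that last figure.

**The result.** Dawn ends highest at 45.0%, with midnight 27.0%, summer 31.3%, autumn 34.5% and winter 24.5%.

    second substrate + coupling partner → second product (k = 0.625 M⁻¹ h⁻¹, Ea = 94.0 kJ mol⁻¹)
    starting material + second substrate → cross product (k = 0.408 M⁻¹ h⁻¹, Ea = 76.0 kJ mol⁻¹)
    starting material + coupling partner → target (k = 0.312 M⁻¹ h⁻¹, Ea = 95.0 kJ mol⁻¹)
    starting material + protic impurity → quenched substrate (k = 13.5 M⁻¹ h⁻¹, Ea = 77.0 kJ mol⁻¹)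
    2 second substrate → self-condensation product (k = 0.0713 M⁻¹ h⁻¹, Ea = 99.0 kJ mol⁻¹)
    target ⇌ isomer of the product (K = 0.220, k = 0.0102 h⁻¹, Ea = 115 kJ mol⁻¹, ΔH = −11.0 kJ mol⁻¹)
    (constants at 70 °C)

**Neighbour.** Winter ends with target 24.5% against the crossing share 0.246, beside isomer of the product 5.35% and cross product 64.9%. The neighbouring flask is winter with second substrate cut to 0.400 equiv. Taken one for one, with protic impurity set aside, that charge leaves a crossing share of 0.600, reached at 6.00 d, later than the level pair life. That flask ends with cross product 32.3%, target 50.2% and isomer of the product 10.9%.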